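## Retrosynthetic overview (ent-kaurane numbering)

1. 21 ⇐ 17. The D-ring allylic alcohol goes on last (SeO2, DMP, Luche) while the C-6 aldehyde rests as a dioxolane.
2. 17 ⇐ 13. Ring D (C-13–C-16) closes by a 5-exo vinyl-radical addition to the C-12=C-13 enone. The C-11 ketone, an auxiliary left by the key step, is then deleted.
3. 13 ⇐ 5 + 10. The δ-lactone ring O–C-20–C-10–C-9–C-8–C-7 forms by joining the carboxyl O to C-20 and C-9 to the quaternary C-10.
4. Enabling feature: in this lactone ring, C-20 and C-10 are the γ- and β-carbons of the C-6 aldehyde (C-6–C-5–C-10–C-20), so ring A is a γ-bromo-β-cyclocitral. The carboxyl O on C-7 and C-9 are the carboxyl oxygen and ortho carbon of ring C, so ring C is the Birch product of 3-methoxybenzoic acid, an acid whose enol ether is nucleophilic at C-9.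
5. Ring order: A (from β-cyclocitral) and C (dearomatised arene), then the lactone, then D.

Key step: step 7

Remark 1: the sense of the salt resolution (step 2) cannot be predicted. The enantiomer of 1-phenylethylamine is chosen so that the salt of the (S)-acid crystallises first.
Remark 2: the lipase in step 5 is assumed to follow the Kazlauskas rule, so the (R)-acetate is hydrolysed and the (S)-acetate is left.

## Route

Step 1
Reactants: 1 3-methoxybenzoic acid
Product: 3 (±)-1-(2-bromoprop-2-enyl)-3-methoxycyclohexa-2,5-diene-1-carboxylic acid, via dilithium Birch dienediolate 2 (not isolated)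
Conditions: Li, t-BuOH (1 equiv), NH3(l)/THF, −78 °C; piperylene; 2,3-dibromopropene, −78 °C; NH4Cl
Reagents that add atoms: 2,3-dibromopropene, C=C(Br)CBr
Why: Birch reductive alkylation of a benzoic acid reduces the ipso and para carbons, keeps the meta methoxy group on an sp2 carbon as an enol ether, and alkylates the enediolate at the ipso carbon to give quaternary C-8 (racemic).

Step 2
Reactants: 3 (±)-1-(2-bromoprop-2-enyl)-3-methoxycyclohexa-2,5-diene-1-carboxylic acid
Product: 5 (S)-1-(2-bromoprop-2-enyl)-3-methoxycyclohexa-2,5-diene-1-carboxylic acid, via phenylethylammonium salt 4 (not isolated)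
Conditions: 1-phenylethylamine (the enantiomer that leads to the (S)-acid), EtOAc, recrystallise; then cold 0.5 M HCl/Et2O, 0 °C, short contact
Reagents that add atoms: none
Why: Classical resolution through diastereomeric ammonium carboxylates fixes C-8, and the salt form also shields the acid-labile enol ether until the brief cold liberation.

Step 3
Reactants: 6 β-cyclocitral
Product: 7 (±)-3-bromo-2,6,6-trimethylcyclohex-1-ene-1-carbaldehyde
Conditions: NBS, AIBN, PhCF3, 80 °C
Reagents that add atoms: N-bromosuccinimide, O=C1CCC(=O)N1Br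
Why: In this Wohl–Ziegler bromination the secondary ring allylic C–H (the future C-1) is abstracted in preference to the primary methyl C–H.

Step 4
Reactants: 7 (±)-3-bromo-2,6,6-trimethylcyclohex-1-ene-1-carbaldehyde
Product: 8 (±)-3-formyl-2,4,4-trimethylcyclohex-2-enyl acetate
Conditions: AgOAc, AcOH, 23 °C
Reagents that add atoms: silver acetate, CC(=O)[O-].[Ag+]
Why: Silver-assisted acetolysis of the activated γ-bromo enal runs without base, so elimination to the dienal should be held back.

Step 5
Reactants: 8 (±)-3-formyl-2,4,4-trimethylcyclohex-2-enyl acetate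
Product: 9 (S)-3-formyl-2,4,4-trimethylcyclohex-2-enyl acetate
Conditions: Burkholderia cepacia lipase, pH 7 phosphate buffer/MTBE, 30 °C, stopped just past half conversion
Reagents that add atoms: none
Why: In this enzymatic kinetic resolution the (R)-acetate (large substituted-vinyl side, medium CH2 side) should hydrolyse faster, leaving the (S)-acetate that carries the C-1 configuration of the target.

Step 6
Reactants: 9 (S)-3-formyl-2,4,4-trimethylcyclohex-2-enyl acetate
Product: 10 (S)-2-(bromomethyl)-3-formyl-4,4-dimethylcyclohex-2-enyl acetate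
Conditions: NBS, AIBN, PhCF3, 80 °C
Reagents that add atoms: N-bromosuccinimide, O=C1CCC(=O)N1Br
Why: In this Wohl–Ziegler bromination the methyl group should react because A(1,2) strain holds the acetate pseudo-axial, leaving C-1–H in the nodal plane of the π system and polarity-deactivated by the acetoxy group.

Step 7
Reactants: 5 (S)-1-(2-bromoprop-2-enyl)-3-methoxycyclohexa-2,5-diene-1-carboxylic acid; 10 (S)-2-(bromomethyl)-3-formyl-4,4-dimethylcyclohex-2-enyl acetate
Product: 13 spiro-lactone enone aldehyde, via allylic ester 11 (not isolated), via β,γ-enone 12 (not isolated)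
Conditions: i-Pr2NEt (1.1 equiv), CH2Cl2, 0 → 23 °C; then −78 °C, Me2AlCl (3 equiv), → −30 °C; then 2 M HCl, THF, 23 °C
Reagents that add atoms: water, O
Why: Proposed new method: the ammonium carboxylate of 5 displaces the primary allylic bromide of 10 (SN2, O–C-20), and Me2AlCl then activates the aldehyde of ester 11 so that the enol-ether carbon C-9 adds to the fully substituted β-carbon C-10, after which aqueous HCl turns the aluminium enolate into the C-6 aldehyde and the methoxycarbenium ion, through β,γ-enone 12, into the conjugated C-11 enone 13. The closest known reaction types are amine or caesium carboxylate allylation and the intramolecular Lewis-acid Mukaiyama–Michael addition of enol ethers to enals and enones that builds quaternary carbons; what is new is the Birch dienol ether as donor, the tetrasubstituted enal as acceptor and the telescoping in one flask. The only ring closed is the δ-lactone, 6-exo-trig at the enal (C-5 stays outside), with the donor double bond also exocyclic to the forming ring. For C-9, the short tether starts at the carboxyl on C-8, so C-10 can only reach the face of the nearly flat diene that carries C-7, anti to the bromoallyl group (cis-fused lactone); for C-10, the pseudo-axial C-1 acetate blocks one face of the enal and attack comes from the other; C-5 is set by protonation and acid equilibration to the equatorial aldehyde trans to C-9. The step needs O-alkylation before C–C bond formation (the bromide is consumed before the Lewis acid is added), C-9 over C-14 (only C-9=C-11 is an enol ether, while C-13=C-14 is a plain alkene) and 1,4- over 1,2-addition (1,2-addition would need an eight-membered ring).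

Step 8
Reactants: 13 spiro-lactone enone aldehyde
Product: 14 C-6 dioxolane of 13
Conditions: (TMSOCH2)2, TMSOTf (5 mol %), CH2Cl2, −78 → −20 °C
Reagents that add atoms: 1,2-bis(trimethylsilyloxy)ethane, C[Si](C)(C)OCCO[Si](C)(C)C
Why: Noyori acetalisation under aprotic conditions takes the saturated aldehyde, while the conjugated C-11 enone is deactivated and the acetate, lactone and vinyl bromide are inert.

Step 9
Reactants: 14 C-6 dioxolane of 13
Product: 15 11-oxo-16-ene tetracycle (bicyclo[3.2.1]octane closed)
Conditions: Bu3SnH (slow addition), AIBN, PhH, 80 °C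
Reagents that add atoms: none
Why: In this reductive radical cyclisation the vinyl radical from the 2-bromoallyl group closes 5-exo-trig on the enone β-carbon C-13, the one-carbon link C-14 allows only the bridged cis closure (which fixes C-13), and the α-keto radical takes H from the stannane.

Step 10
Reactants: 15 11-oxo-16-ene tetracycle
Product: 17 11-deoxy-16-ene tetracycle, via tosylhydrazone 16 (not isolated)
Conditions: TsNHNH2, EtOH, 50 °C; concentrate; catecholborane, CHCl3, −10 °C; NaOAc·3H2O, reflux
Reagents that add atoms: none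
Why: Caglioti–Kabalka deoxygenation removes the auxiliary ketone under near-neutral conditions that spare the lactone, acetate, acetal and alkene, and C-9–H lies close to the C=N plane and should not epimerise.

Step 11
Reactants: 17 11-deoxy-16-ene tetracycle
Product: 18 15-exo-alcohol (15-epimer series)
Conditions: SeO2 (0.5 equiv), t-BuOOH, CH2Cl2, 23 °C
Reagents that add atoms: tert-butyl hydroperoxide, CC(C)(C)OO
Why: SeO2 allylic hydroxylation (ene, then [2,3]-shift) can only use the C-15 hydrogens because bridgehead C-13–H cannot give an alkene, and it delivers oxygen from the open exo face, which the next two steps correct.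

Step 12
Reactants: 18 15-exo-alcohol
Product: 19 16-en-15-one
Conditions: Dess–Martin periodinane, CH2Cl2, 23 °C
Reagents that add atoms: none
Why: Dess–Martin oxidation of the only free hydroxyl gives the α-methylene ketone without touching the acetal, acetate or lactone.

Step 13
Reactants: 19 16-en-15-one
Product: 20 15-endo-alcohol dioxolane
Conditions: NaBH4, CeCl3·7H2O, MeOH, −78 °C
Reagents that add atoms: none
Why: In the Luche 1,2-reduction hydride comes from the exo face (the side of the one-carbon bridge C-14), so the hydroxyl ends endo, cis to C-9, as in the target.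

Step 14
Reactants: 20 15-endo-alcohol dioxolane
Product: 21 target
Conditions: 1 M HCl, THF, 23 °C
Reagents that add atoms: water, O
Why: Acetal hydrolysis frees the equatorial C-6 aldehyde, and the allylic alcohol next to the acyl-bearing quaternary C-8 should not ionise under these mild conditions.

## Compound list

1 | 3-methoxybenzoic acid | COc1cccc(c1)C(=O)O | starting material
2 | dilithium (3-methoxycyclohexa-2,5-dienylidene)methanediolate | COC1=CC(=C([O-])[O-])C=CC1.[Li+].[Li+] | intermediate
3 | (±)-1-(2-bromoprop-2-enyl)-3-methoxycyclohexa-2,5-diene-1-carboxylic acid | COC1=CC(CC(=C)Br)(C(=O)O)C=CC1 | intermediate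
4 | 1-phenylethylammonium salt of the (S)-acid (configuration of the amine not encoded in the SMILES) | COC1=C[C@@](CC(=C)Br)(C(=O)[O-])C=CC1.CC([NH3+])c1ccccc1 | intermediate
5 | (S)-1-(2-bromoprop-2-enyl)-3-methoxycyclohexa-2,5-diene-1-carboxylic acid | COC1=C[C@@](CC(=C)Br)(C(=O)O)C=CC1 | intermediate
6 | β-cyclocitral (2,6,6-trimethylcyclohex-1-ene-1-carbaldehyde) | CC1=C(C=O)C(C)(C)CCC1 | starting material
7 | (±)-3-bromo-2,6,6-trimethylcyclohex-1-ene-1-carbaldehyde | CC1=C(C=O)C(C)(C)CCC1Br | intermediate
8 | (±)-3-formyl-2,4,4-trimethylcyclohex-2-enyl acetate | CC1=C(C=O)C(C)(C)CCC1OC(C)=O | intermediate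
9 | (S)-3-formyl-2,4,4-trimethylcyclohex-2-enyl acetate | CC1=C(C=O)C(C)(C)CC[C@@H]1OC(C)=O | intermediate
10 | (S)-2-(bromomethyl)-3-formyl-4,4-dimethylcyclohex-2-enyl acetate | BrCC1=C(C=O)C(C)(C)CC[C@@H]1OC(C)=O | intermediate
11 | [(6S)-6-acetoxy-2-formyl-3,3-dimethylcyclohex-1-enyl]methyl ester of acid 5 | COC1=C[C@@](CC(=C)Br)(C(=O)OCC2=C(C=O)C(C)(C)CC[C@@H]2OC(C)=O)C=CC1 | intermediate
12 | spiro-lactone with C-11 ketone and C-13=C-14 alkene; 2-bromoallyl on C-8 trans to C-10; C-1, C-5, C-8, C-9, C-10 as in 21 | O=C1CC=C[C@@]2(CC(=C)Br)[C@@H]1[C@]1(COC2=O)[C@@H](OC(C)=O)CCC(C)(C)[C@H]1C=O | intermediate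
13 | spiro-lactone enone aldehyde (C-11 ketone conjugated with C-12=C-13; otherwise as 12) | O=C1C=CC[C@@]2(CC(=C)Br)[C@@H]1[C@]1(COC2=O)[C@@H](OC(C)=O)CCC(C)(C)[C@H]1C=O | intermediate
14 | C-6 1,3-dioxolane of 13 | O=C1C=CC[C@@]2(CC(=C)Br)[C@@H]1[C@]1(COC2=O)[C@@H](OC(C)=O)CCC(C)(C)[C@H]1C1OCCO1 | intermediate
15 | 11-oxo-16-ene tetracycle, C-6 dioxolane, C-13 as in 21 | C=C1[C@@H]2CC(=O)[C@@H]3[C@](C2)(C(=O)OC[C@]32[C@@H](OC(C)=O)CCC(C)(C)[C@H]2C2OCCO2)C1 | intermediate
16 | C-11 tosylhydrazone of 15 | C=C1[C@@H]2CC(=NNS(=O)(=O)c4ccc(C)cc4)[C@@H]3[C@](C2)(C(=O)OC[C@]32[C@@H](OC(C)=O)CCC(C)(C)[C@H]2C2OCCO2)C1 | intermediate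
17 | 11-deoxy-16-ene tetracycle, C-6 dioxolane | C=C1[C@@H]2CC[C@@H]3[C@](C2)(C(=O)OC[C@]32[C@@H](OC(C)=O)CCC(C)(C)[C@H]2C2OCCO2)C1 | intermediate
18 | 15-exo-alcohol (OH trans to C-9 on ring D), C-6 dioxolane | C=C1[C@@H]2CC[C@@H]3[C@](C2)(C(=O)OC[C@]32[C@@H](OC(C)=O)CCC(C)(C)[C@H]2C2OCCO2)[C@H]1O | intermediate
19 | 16-en-15-one, C-6 dioxolane | C=C1[C@@H]2CC[C@@H]3[C@](C2)(C(=O)OC[C@]32[C@@H](OC(C)=O)CCC(C)(C)[C@H]2C2OCCO2)C1=O | intermediate
20 | 15-endo-alcohol (OH cis to C-9 on ring D), C-6 dioxolane | C=C1[C@@H]2CC[C@@H]3[C@](C2)(C(=O)OC[C@]32[C@@H](OC(C)=O)CCC(C)(C)[C@H]2C2OCCO2)[C@@H]1O | intermediate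
21 | target, (1S,5R,8S,9S,10S,13R,15R) in ent-kaurane numbering | C=C1[C@@H]2CC[C@@H]3[C@](C2)(C(=O)OC[C@]32[C@@H](OC(C)=O)CCC(C)(C)[C@H]2C=O)[C@@H]1O | target

## Step count

Total steps: 14. The longest linear sequence is 12 steps (6 → 21, steps 3–14).

## Steps most likely to fail

**Step 7 (Proposed new method).**
- What may go wrong: the congested β-carbon may resist attack, so the enol ether is instead protonated or the ester is degraded by the Lewis acid. An acid-induced aldol closure between C-12 and the aldehyde may also follow during the work-up.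
- Fallback (known chemistry, from 10 and 5, returning at 13): the electrophile is changed from a Lewis-acid-complexed aldehyde to an acetal-derived alkoxyallyl cation, and the two bonds are made stepwise.
  - Compound 10 is converted with HC(OMe)3 and catalytic CSA in MeOH into the bromo dimethyl acetal F1.
  - Cs2CO3 in DMF with 5 gives the isolated ester acetal F2.
  - Catalytic TMSOTf with 2,6-di-tert-butylpyridine in CH2Cl2 at −78 °C (Noyori-type addition of an enol ether to an acetal, here in the vinylogous sense enforced by ring size) gives the doubly masked spiro-lactone F3.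
  - 2 M HCl in THF hydrolyses F3 to 13.

**Step 2.**
- What may go wrong: the salts may discriminate poorly on crystallisation, or the enol ether may hydrolyse during liberation of the acid.
- Fallback (from 3, returning at 13): no resolution is done. Racemic 3 goes into step 7 with enantiopure 10. Ester 11 then forms beside its C-8 epimeric ester F4. Both cyclise, and 13 is separated by chromatography from the 8,9-diastereomeric spiro-lactone F5.

**Step 6.**
- What may go wrong: hydrogen abstraction at C-1–H or at the formyl C–H, or double bromination.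
- Fallback (from 9, returning at 10): the bromination is done by an ionic route. TBSOTf and Et3N remove a methyl proton to give the cross-conjugated silyl dienol ether F6, and NBS in THF at −78 °C brominates its exocyclic methylene terminus to give 10.

## Further compounds

F1 | step 7 | (S)-2-(bromomethyl)-3-(dimethoxymethyl)-4,4-dimethylcyclohex-2-enyl acetate | BrCC1=C(C(OC)OC)C(C)(C)CC[C@@H]1OC(C)=O
F2 | step 7 | ester of acid 5 with the allylic alcohol part of F1 | COC1=C[C@@](CC(=C)Br)(C(=O)OCC2=C(C(OC)OC)C(C)(C)CC[C@@H]2OC(C)=O)C=CC1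
F3 | step 7 | spiro-lactone with C-11 dimethyl ketal, C-13=C-14 alkene and C-5=C-6 methyl enol ether | COC1(OC)CC=C[C@@]2(CC(=C)Br)[C@@H]1[C@]1(COC2=O)[C@@H](OC(C)=O)CCC(C)(C)C1=COC
F4 | step 2 | C-8 epimer of ester 11 | COC1=C[C@](CC(=C)Br)(C(=O)OCC2=C(C=O)C(C)(C)CC[C@@H]2OC(C)=O)C=CC1
F5 | step 2 | 8,9-diastereomer of 13 | O=C1C=CC[C@]2(CC(=C)Br)[C@H]1[C@]1(COC2=O)[C@@H](OC(C)=O)CCC(C)(C)[C@H]1C=O
F6 | step 6 | (S)-3-[(tert-butyldimethylsilyloxy)methylidene]-4,4-dimethyl-2-methylidenecyclohexyl acetate | C=C1[C@@H](OC(C)=O)CCC(C)(C)C1=CO[Si](C)(C)C(C)(C)C
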